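**Retrosynthetic overview**

1. Feature: chroman C3 is a CH carrying two one-carbon arms, C2 (in ring C, bound to O1) and C1' (a carbon of quinone ring B). Traced back to two CH2OH groups they are enantiotopic, so C3 is set by choosing which hydroxyl forms O1–C8a.
2. Ring B (last): the 2,3-dimethoxyquinone is opened by a Moore rearrangement to a 4-alkynyl-4-hydroxycyclobutenone, that is dimethyl squarate plus the lithium acetylide made from (6,7,8-trimethoxychroman-3-yl)methanol by oxidation and Corey–Fuchs homologation.
3. Ring C (key): O1–C8a is cut to 2-(2-iodo-3,4,5-trimethoxybenzyl)propane-1,3-diol, closed by a desymmetrising O-arylation with CuI and a chiral 1,2-diamine.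
4. The diol goes back to diethyl malonate and 2-iodo-3,4,5-trimethoxybenzyl bromide, made from 3,4,5-trimethoxybenzyl alcohol.
5. Ring order: ring A is bought, ring C closes in step 5, ring B forms in step 9 without any oxidant.

Key step: step 5

Assumption: which antipode of the diamine leads to the (S)-alcohol 8 cannot be derived safely on paper. The (1R,2R)-ligand is written, and its mirror image, equally available, takes its place if a first run of step 5 (Mosher ester analysis of 8) shows the other sense.

**Route**

Step 1
Reactants: 1 3,4,5-trimethoxybenzyl alcohol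
Product: 2 (2-iodo-3,4,5-trimethoxyphenyl)methanol
Conditions: I2, CF3CO2Ag, CHCl3, 0 °C to rt
Reagents that add atoms: iodine, II
Why: Silver-assisted electrophilic aromatic iodination, in which the two free ring positions are equivalent and activated by the methoxy groups, so only one regioisomer can form and the iodine introduced slows a second substitution.

Step 2
Reactants: 2 (2-iodo-3,4,5-trimethoxyphenyl)methanol
Product: 3 1-(bromomethyl)-2-iodo-3,4,5-trimethoxybenzene
Conditions: PBr3 (0.4 equiv), CH2Cl2, 0 °C
Reagents that add atoms: phosphorus tribromide, BrP(Br)Br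
Why: Conversion of a primary benzylic alcohol into its bromide with PBr3 (SN2 on the alkyl phosphite), run cold and short so that the aryl methyl ethers are not touched.

Step 3
Reactants: 3 1-(bromomethyl)-2-iodo-3,4,5-trimethoxybenzene; 4 diethyl malonate
Product: 6 diethyl 2-(2-iodo-3,4,5-trimethoxybenzyl)malonate, via sodium diethyl malonate 5 (not isolated)
Conditions: 4 (2.5 equiv), NaH (1.2 equiv), THF, 0 °C; then 3, 0 °C to rt
Reagents that add atoms: none
Why: Malonic ester alkylation, in which the sodium enolate displaces the benzylic bromide by SN2 and the excess of malonate keeps the monoalkylated product from reacting a second time.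

Step 4
Reactants: 6 diethyl 2-(2-iodo-3,4,5-trimethoxybenzyl)malonate
Product: 7 2-(2-iodo-3,4,5-trimethoxybenzyl)propane-1,3-diol
Conditions: LiBH4 (3 equiv), THF, 0 °C to 50 °C; then 1 M HCl, 0 °C
Reagents that add atoms: none
Why: Hydride reduction of both esters with LiBH4 should give the prochiral 1,3-diol, and this reagent, unlike LiAlH4, leaves the aryl iodide in place.

Step 5
Reactants: 7 2-(2-iodo-3,4,5-trimethoxybenzyl)propane-1,3-diol
Product: 8 (S)-(6,7,8-trimethoxychroman-3-yl)methanol
Conditions: CuI (10 mol%), (1R,2R)-N,N'-dimethylcyclohexane-1,2-diamine (20 mol%), Cs2CO3 (2 equiv), MeCN (0.05 M), 40 °C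
Reagents that add atoms: none
Why: Cs2CO3 turns one hydroxyl into an alkoxide on the diamine-bound cuprous centre, the neighbouring C–I bond adds oxidatively to give an aryl(alkoxy) trivalent copper species, and C–O reductive elimination forms O1–C8a and returns CuI. The closest known reaction type is the copper-catalysed enantioselective desymmetrising intramolecular O-arylation of 2-(2-halobenzyl)propane-1,3-diols, an asymmetric Ullmann ether synthesis. Ring C closes as a six-membered ring in exo fashion at the arene carbon that carried iodine, by way of a seven-membered cuprocycle. C3, the only new stereocentre, is controlled by the twofold-symmetric chiral diamine on copper, which makes the two diastereomeric alkoxide complexes, one from each enantiotopic CH2OH group, cyclise at different rates. The step needs group selectivity between the two hydroxyls and ring closure in preference to intermolecular etherification; the mirror symmetry of 7, its single C–I bond, the dilution and the nearness of the alkoxide to the iodide secure the second, while the first rests on the ligand acting against the steric pressure of the methoxy group beside iodine. Because 8 has no halide left, no later coupling can change its enantiomeric purity, and an iodide rather than a bromide is used so that oxidative addition stays fast despite that flanking methoxy group.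

Step 6
Reactants: 8 (S)-(6,7,8-trimethoxychroman-3-yl)methanol
Product: 9 (R)-6,7,8-trimethoxychroman-3-carbaldehyde
Conditions: Dess–Martin periodinane (1.2 equiv), NaHCO3, CH2Cl2, 0 °C to rt; crude product used at once
Reagents that add atoms: none
Why: Dess–Martin oxidation of a primary alcohol stops at the aldehyde under buffered, non-basic conditions, so C3 next to the formyl group should neither enolise nor lose the aryloxide by β-elimination (the descriptor changes only through the priority rules).

Step 7
Reactants: 9 (R)-6,7,8-trimethoxychroman-3-carbaldehyde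
Product: 10 (S)-3-(2,2-dibromovinyl)-6,7,8-trimethoxychroman
Conditions: CBr4, PPh3, Zn, CH2Cl2, rt (ylide formed first); then 9, 0 °C to rt
Reagents that add atoms: carbon tetrabromide, BrC(Br)(Br)Br
Why: Ramirez dibromoolefination, the first stage of the Corey–Fuchs sequence, is a Wittig-type reaction that in its zinc variant is free of base and of Ph3PBr2, which should keep C3 intact.

Step 8
Reactants: 10 (S)-3-(2,2-dibromovinyl)-6,7,8-trimethoxychroman; 11 dimethyl squarate
Product: 14 4-hydroxy-2,3-dimethoxy-4-{[(S)-6,7,8-trimethoxychroman-3-yl]ethynyl}cyclobut-2-en-1-one, via lithium acetylide 12 (not isolated), via lithium alkoxide 13 (not isolated)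
Conditions: n-BuLi (2.05 equiv), THF, –78 °C; then 11 (1.2 equiv), –78 °C; sat. aq. NH4Cl, –78 °C
Reagents that add atoms: none
Why: Second stage of the Corey–Fuchs sequence, in which bromine–lithium exchange, a Fritsch–Buttenberg–Wiechell 1,2-hydride shift and deprotonation give the lithium acetylide, which adds 1,2 to one carbonyl of the squarate; the carbinol carbon forms as both epimers, which is of no consequence because it is lost in step 9.

Step 9
Reactants: 14 4-hydroxy-2,3-dimethoxy-4-{[(S)-6,7,8-trimethoxychroman-3-yl]ethynyl}cyclobut-2-en-1-one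
Product: 16 abruquinone B, via alkynylvinylketene 15 (not isolated)
Conditions: p-xylene (0.01 M, degassed), reflux (138 °C), argon, short heating
Reagents that add atoms: none
Why: Moore rearrangement, in which conrotatory 4π ring opening with the hydroxyl turning outward gives the alkynylvinylketene, this closes to the six-membered diradical and the hydroxyl hydrogen moves to carbon to give the quinone; an alkyl-substituted alkyne favours six- over five-membered closure, and as no oxidant or base is present ring A and C3 should stay as they are.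

**Compound list**

1 | 3,4,5-trimethoxybenzyl alcohol | COc1cc(CO)cc(OC)c1OC | starting material
2 | (2-iodo-3,4,5-trimethoxyphenyl)methanol | COc1cc(CO)c(I)c(OC)c1OC | intermediate
3 | 1-(bromomethyl)-2-iodo-3,4,5-trimethoxybenzene | COc1cc(CBr)c(I)c(OC)c1OC | intermediate
4 | diethyl malonate | CCOC(=O)CC(=O)OCC | starting material
5 | sodium diethyl malonate (sodium enolate of 4) | [Na+].CCOC(=O)[CH-]C(=O)OCC | intermediate (not isolated)
6 | diethyl 2-(2-iodo-3,4,5-trimethoxybenzyl)malonate | CCOC(=O)C(Cc1cc(OC)c(OC)c(OC)c1I)C(=O)OCC | intermediate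
7 | 2-(2-iodo-3,4,5-trimethoxybenzyl)propane-1,3-diol (prochiral) | COc1cc(CC(CO)CO)c(I)c(OC)c1OC | intermediate
8 | (S)-(6,7,8-trimethoxychroman-3-yl)methanol | OC[C@H]1COc2c(cc(OC)c(OC)c2OC)C1 | intermediate
9 | (R)-6,7,8-trimethoxychroman-3-carbaldehyde | O=C[C@H]1COc2c(cc(OC)c(OC)c2OC)C1 | intermediate
10 | (S)-3-(2,2-dibromovinyl)-6,7,8-trimethoxychroman | BrC(Br)=C[C@H]1COc2c(cc(OC)c(OC)c2OC)C1 | intermediate
11 | dimethyl squarate (3,4-dimethoxycyclobut-3-ene-1,2-dione) | COC1=C(OC)C(=O)C1=O | starting material
12 | {[(S)-6,7,8-trimethoxychroman-3-yl]ethynyl}lithium | [Li]C#C[C@H]1COc2c(cc(OC)c(OC)c2OC)C1 | intermediate (not isolated)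
13 | lithium alkoxide of 14 | [Li+].COC1=C(OC)C([O-])(C#C[C@H]2COc3c(cc(OC)c(OC)c3OC)C2)C1=O | intermediate (not isolated)
14 | 4-hydroxy-2,3-dimethoxy-4-{[(S)-6,7,8-trimethoxychroman-3-yl]ethynyl}cyclobut-2-en-1-one, both epimers at the carbinol carbon | COC1=C(OC)C(O)(C#C[C@H]2COc3c(cc(OC)c(OC)c3OC)C2)C1=O | intermediate
15 | (Z)-4-hydroxy-2,3-dimethoxy-6-[(S)-6,7,8-trimethoxychroman-3-yl]hexa-1,3-dien-5-yn-1-one (alkynyl group cis to the ketene carbon) | O=C=C(OC)/C(OC)=C(/O)C#C[C@H]1COc2c(cc(OC)c(OC)c2OC)C1 | intermediate (not isolated)
16 | abruquinone B, 2,3-dimethoxy-5-[(3S)-6,7,8-trimethoxychroman-3-yl]cyclohexa-2,5-diene-1,4-dione | COC1=C(OC)C(=O)C([C@H]2COc3c(cc(OC)c(OC)c3OC)C2)=CC1=O | target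

**Step count**

Total steps: 9. Longest linear sequence: 9 steps (1 to 16); 4 and 11 enter as bought building blocks.

**Steps most likely to fail**

Step 5. The ligand may discriminate poorly between the enantiotopic hydroxymethyl groups, or oxidative addition at the iodide crowded by the neighbouring methoxy group may be slow enough for hydrodeiodination to compete. The fallback sets out from diol 7 and lets an enzyme set the stereocentre before an achiral ring closure. Lipase-catalysed monoacetylation (Burkholderia cepacia lipase or porcine pancreatic lipase, chosen by screening for the antipode needed, vinyl acetate, t-BuOMe) should give (S)-3-hydroxy-2-(2-iodo-3,4,5-trimethoxybenzyl)propyl acetate F1. A 1,3-diol monoacetate scrambles by acyl migration under carbonate base, so the free hydroxyl is first covered with dihydropyran and pyridinium p-toluenesulfonate, giving (2S)-2-(2-iodo-3,4,5-trimethoxybenzyl)-3-(tetrahydro-2H-pyran-2-yloxy)propyl acetate F2. K2CO3 in methanol at 0 °C then removes the acetate to give (2R)-3-(2-iodo-3,4,5-trimethoxyphenyl)-2-[(tetrahydro-2H-pyran-2-yloxy)methyl]propan-1-ol F3. Ullmann ring closure with CuI, 1,10-phenanthroline and Cs2CO3 in toluene at 100 °C, with no chiral ligand, gives 2-{[(3R)-6,7,8-trimethoxychroman-3-yl]methoxy}tetrahydro-2H-pyran F4. TsOH in methanol brings the sequence back to alcohol 8.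

Step 9. The ketene may partition toward five-membered ring closure (an alkylidene cyclopentenedione), or configuration at C3 may erode at 138 °C. The fallback sets out from dibromoolefin 10 and reaches ring B by a pericyclic path that has no five-membered alternative. Pd(PPh3)4 with Bu3SnH removes the bromine trans to the chroman and should give (S,Z)-3-(2-bromovinyl)-6,7,8-trimethoxychroman F7. t-BuLi (2 equiv, Et2O, –78 °C) gives {(Z)-2-[(S)-6,7,8-trimethoxychroman-3-yl]vinyl}lithium F8, which adds to dimethyl squarate 11 and after NH4Cl quench gives 4-hydroxy-2,3-dimethoxy-4-{(Z)-2-[(S)-6,7,8-trimethoxychroman-3-yl]vinyl}cyclobut-2-en-1-one F9. Heating in toluene (electrocyclic ring opening, 6π ring closure, tautomerisation) gives 2,3-dimethoxy-5-[(3S)-6,7,8-trimethoxychroman-3-yl]benzene-1,4-diol F10. Ag2O in Et2O oxidises this hydroquinone, which is far more easily oxidised than ring A, and the sequence ends at target 16.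

Step 6. Configuration at C3 may be lost by enolisation of the aldehyde, or ring C may open by β-elimination of the aryloxide, during oxidation and olefination. The fallback sets out from alcohol 8 and avoids any carbonyl group at C1'. I2, PPh3 and imidazole in CH2Cl2 give (R)-3-(iodomethyl)-6,7,8-trimethoxychroman F5. LiCHBr2, made from CH2Br2 and LiN(i-Pr)2 in THF/DMPU at –90 °C, is alkylated by this iodide to give (S)-3-(2,2-dibromoethyl)-6,7,8-trimethoxychroman F6. LiN(i-Pr)2 (3 equiv, THF, –78 °C to –20 °C) effects double dehydrobromination and deprotonation, and the sequence rejoins the route at lithium acetylide 12, which is treated with dimethyl squarate 11 as in step 8.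

**Further compounds**

F1 | step 5 | (S)-3-hydroxy-2-(2-iodo-3,4,5-trimethoxybenzyl)propyl acetate | OC[C@H](Cc1cc(OC)c(OC)c(OC)c1I)COC(C)=O
F2 | step 5 | (2S)-2-(2-iodo-3,4,5-trimethoxybenzyl)-3-(tetrahydro-2H-pyran-2-yloxy)propyl acetate, both epimers at the acetal carbon | C1CCOC(C1)OC[C@H](Cc2cc(OC)c(OC)c(OC)c2I)COC(C)=O
F3 | step 5 | (2R)-3-(2-iodo-3,4,5-trimethoxyphenyl)-2-[(tetrahydro-2H-pyran-2-yloxy)methyl]propan-1-ol, both epimers at the acetal carbon | C1CCOC(C1)OC[C@H](Cc2cc(OC)c(OC)c(OC)c2I)CO
F4 | step 5 | 2-{[(3R)-6,7,8-trimethoxychroman-3-yl]methoxy}tetrahydro-2H-pyran, both epimers at the acetal carbon | C1CCOC(C1)OC[C@H]2COc3c(cc(OC)c(OC)c3OC)C2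
F5 | step 6 | (R)-3-(iodomethyl)-6,7,8-trimethoxychroman | IC[C@H]1COc2c(cc(OC)c(OC)c2OC)C1
F6 | step 6 | (S)-3-(2,2-dibromoethyl)-6,7,8-trimethoxychroman | BrC(Br)C[C@H]1COc2c(cc(OC)c(OC)c2OC)C1
F7 | step 9 | (S,Z)-3-(2-bromovinyl)-6,7,8-trimethoxychroman | Br/C=C\[C@H]1COc2c(cc(OC)c(OC)c2OC)C1
F8 | step 9 | {(Z)-2-[(S)-6,7,8-trimethoxychroman-3-yl]vinyl}lithium | [Li]/C=C\[C@H]1COc2c(cc(OC)c(OC)c2OC)C1
F9 | step 9 | 4-hydroxy-2,3-dimethoxy-4-{(Z)-2-[(S)-6,7,8-trimethoxychroman-3-yl]vinyl}cyclobut-2-en-1-one, both epimers at the carbinol carbon | COC1=C(OC)C(O)(/C=C\[C@H]2COc3c(cc(OC)c(OC)c3OC)C2)C1=O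
F10 | step 9 | 2,3-dimethoxy-5-[(3S)-6,7,8-trimethoxychroman-3-yl]benzene-1,4-diol | COc1c(OC)c(O)c([C@H]2COc3c(cc(OC)c(OC)c3OC)C2)cc1O
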